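## Analysis of the target

Kanzonol L is an isoflavone. Its 4H-chromen-4-one (rings A and C) carries hydroxyls at C-5 and C-7 and 3-methylbut-2-enyl (prenyl) groups at C-6 and C-8, so ring A is hexasubstituted. Ring B is bonded to C-3 through C-1'. It carries the ether oxygen of a 2,2-dimethyl-2H-pyran (ring D) at C-2', the styrenyl carbon of that pyran at C-3', a free hydroxyl at C-4' and hydrogens at C-5' and C-6'. The molecule has no stereocentre and no double bond of variable geometry, so every problem is one of regiochemistry or chemoselectivity. The sensitive groups are the two prenyl groups, each flanked by phenolic oxygens and prone to acid-induced chroman formation, the chromene double bond, and the electron-rich phenols. With three electron-rich alkenes present, electrophilic oxidants such as halogens, peracids and trivalent thallium or iodine reagents cannot be used late in the route. The hardest point is ring B: O-2' and O-4' both flank C-3', and ring D must close on O-2' only, whereas in a free 2',4'-diol the unhindered, non-chelated O-4' would react first. The second hard point is building ring C onto the crowded ring A without touching the alkenes. The strategy rests on the substitution pattern of ring B, carbon at C-1', oxygen at C-2', carbon at C-3', oxygen at C-4'. This pattern maps onto a vinylketene (C-2', C-5', C-6', C-1') and an oxygen-substituted alkyne (C-3', C-4'), so the two oxygens come from different reactants and emerge already differentiated.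

## Retrosynthetic reasoning

Ring C is opened first, at the O-1 to C-2 bond. Target 30 goes back to the formyl ketone 27, in which all four phenols are masked as methoxymethyl ethers. The forward step has to remove the four acetals, let the hydroxyl next to the ketone add to the formyl carbon and lose water. Doing this last keeps the phenols masked through every basic and Lewis-acidic step.

The C-3 to C-4 bond of the isoflavone is traced to a 1,2-shift of the ring A aroyl group. 27 comes from the trans-epoxide 26, and 26 from the chalcone 25, in which the two aryl groups are still 1,3-related. This path is chosen over oxidative aryl migrations because its only oxidant is nucleophilic and attacks the enone alone. The forward steps must epoxidise 25 without touching the prenyl or chromene alkenes, then open 26 at the benzylic carbon so that the aroyl group and not hydrogen migrates. The epoxidation requires the oxygen ortho to the ketone to be protected, hence full protection of ring A.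

The enone double bond of 25 is cut into ketone 24 and aldehyde 20. This is the convergent union of the two halves by an aldol condensation, and it places all the risk of fragment synthesis before the coupling.

Ketone 24 is the tris-methoxymethyl ether of triol 23. The two aryl to CH2 bonds of 23 are cut to give 2,4,6-trihydroxyacetophenone 21 and two equivalents of prenyl bromide 22. The acetyl group blocks one ring position, so C-alkylation can only occur at the two carbons that become C-6 and C-8.

Aldehyde 20 comes from phenol 19, and 19 from the silyl ether acetal 17. The silyl group is needed for the ring-forming step, but it sits para to what becomes a formyl and then an enone carbon. An aryl silyl ether so activated would be cleaved by the aqueous base of the condensation and by alkaline peroxide. It is therefore exchanged for a methoxymethyl ether at the stage of 19, so that one acid treatment at the end removes all four protecting groups.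

Ring D of 17 is cut at its oxygen to quaternary carbon bond, which leads to the ortho-prenylphenol 15. The forward reaction is an oxidative cyclisation of the prenyl group onto the neighbouring hydroxyl. In 15 only O-2' is free, so the direction of closure is not a selectivity question.

The benzene ring of 15 is cut at three bonds, C-2' to C-3', C-4' to C-5' and C-2' to C-1', which gives the diazo enone 5 and the siloxyalkyne 10. In the forward sense 5 becomes the vinylketene 11, and the sequence runs through 12, 13 and 14 to 15. The ketene oxygen becomes the free 2'-hydroxyl, the alkyne oxygen keeps its silyl group at C-4', and the prenyl group arrives on the alkyne at C-3'. This is the only disconnection that delivers the tetrasubstituted ring with its oxygens already distinguished and with the C-1' carbon at the aldehyde oxidation level.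

Both partners are reached in two steps each. 5 comes by diazo transfer from the enone 3, which is made from aldehyde 1 and ylide 2 by olefination. 10 comes from the ester 7 of acid 6 by one-carbon homologation to the ynolate 9 and O-silylation.

## Alternatives that were turned down

Alternative 1: The two aryl to CH2 bonds of ring A are cut last. The precursor is A2, the 5,7-bis(1,1-dimethylallyl) ether of the complete isoflavone with O-4' silylated. Heating A2 should bring about two aromatic Claisen rearrangements, O-5 to C-6 and O-7 to C-8, each with allyl inversion so that the tertiary ether becomes a normal prenyl group. This gives A1, and desilylation would finish the synthesis.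
- For: the prenyl groups appear at the end, the core can be assembled on an unsubstituted ring A, the poorly selective C-alkylation of step 9 is avoided, and no acid touches a prenylated phenol. On these points it is stronger than the chosen route.
- Against: the O-7 group has two free ortho positions. If it moves to C-6, the O-5 group has no ortho carbon left and can reach C-8 only by two consecutive shifts, arriving as the reverse isomer, or it is lost by elimination, which tertiary allyl aryl ethers undergo readily on heating.
- Against: A2 requires two tertiary allylic ethers, one of them on the chelated O-5, which costs several steps.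
- Against: it does not address ring B, which would still need a solution of its own.
- Comparison: the chosen route gives up the late prenylation. In return it has a two-step ring A fragment and a ring B whose regiochemistry is decided by bond polarity and not by competing migration rates.

Alternative 2: Ring C is cut at O-1 to C-8a and C-4 to C-4a. The partners are the silyl triflate A4, precursor of a fully substituted ring A aryne, and the ring B methoxyacrylic acid A5. Fluoride should release the aryne and the carboxylate of A5 should add at C-8a, the aryne carbon remote from the inductively withdrawing O-5. The aryl anion at C-4a would then take the acyl carbon, and the freed phenoxide would displace methoxide at C-2 to give A3. Acid would remove three acetals.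
- For: it is the most convergent plan. Both elaborated halves are joined and ring C is closed in one flask, with no chalcone, epoxide or Lewis-acid rearrangement. It is stronger than the chosen route in convergence and in the number of operations after fragment union.
- Against: A4 is a hexasubstituted benzene whose preparation is long.
- Against: the carboxylate must attack an aryne carbon flanked by a prenyl group.
- Against: the aryl anion can be protonated by the acid before it reaches the acyl carbon through a four-membered transition state, which would give an aryl ester.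
- Against: arynes undergo ene reactions with trisubstituted alkenes that carry allylic hydrogens, and A4 has two such groups.
- Against: A5 must still be made from a ring B with differentiated oxygens, so the central problem is only moved, and the final acid deprotection is the same as in the chosen route.
- Comparison: the chosen route offers a known ring C construction from two short fragments and solves ring B itself.

Alternative 3: Ring B is cut at C-1' to C-6'. The precursor is the triketide A7, a 3,5-dioxoheptanoate with the prenyl group on C-4 and a masked aldehyde at C-7. Mild aqueous acid should free the aldehyde and buffered base should let C-2 add to it. Dehydration and enolisation would then give the aromatic ester A6.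
- For: no diazo compound, no photochemistry and no moisture-sensitive alkyne are needed, the materials are cheap, and the prenyl group is set by enolate alkylation between the two ketones. In operational simplicity and scalability it is stronger than the chosen route.
- Against: A6 has both hydroxyls free. The hydrogen bond of O-2' to the ester makes O-4' the more reactive, which is the wrong oxygen for ring D. O-4' must therefore be protected selectively before closure, so selectivity rests on chelation and not on construction.
- Against: the ester has to be brought to the aldehyde oxidation level in two further steps.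
- Against: A7 can cyclise in other modes, by lactonisation through an enol oxygen or by Claisen-type closure, and its alkylation can stray to C-2 or to oxygen.
- Comparison: the chosen route delivers from its ring-forming step a free O-2', a protected O-4' and a carbon at C-1' that is already an aldehyde equivalent.

Key step: step 5

Assumption: aldehyde 1 is used as its commercial aqueous solution; 12, 14, 26, 27, 28 and 29 are racemic or stereochemically mixed, which does not matter because the target has no stereocentre.

Step 1
Reactants: 1 2,2-dimethoxyacetaldehyde; 2 1-(triphenyl-λ5-phosphanylidene)propan-2-one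
Product: 3 (E)-5,5-dimethoxypent-3-en-2-one
Conditions: CH2Cl2/H2O, rt
Reagents that add atoms: none
Why: Wittig olefination with a ketone-stabilised ylide; such ylides tolerate water, react with the free aldehyde in equilibrium with its hydrate and give the E-enone.

Step 2
Reactants: 3 (E)-5,5-dimethoxypent-3-en-2-one
Product: 5 (E)-1-diazo-5,5-dimethoxypent-3-en-2-one, via trifluoroacetyl diketone 4 (not isolated)
Conditions: LiN(SiMe3)2, THF, −78 °C; CF3CO2CH2CF3; cold dilute HCl wash; then MsN3, Et3N, H2O, MeCN, rt
Reagents that add atoms: methanesulfonyl azide, CS(=O)(=O)N=[N+]=[N-] (supplies the N2 unit); 2,2,2-trifluoroethyl trifluoroacetate, O=C(OCC(F)(F)F)C(F)(F)F (its CF3CO group is carried by 4 and lost again)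
Why: Detrifluoroacetylative diazo transfer: the kinetic lithium enolate of the methyl ketone is trifluoroacetylated to 4, whose doubly activated methylene takes the diazo group from the sulfonyl azide while the trifluoroacetyl group leaves on the sulfonamide nitrogen. Apart from the brief cold acid wash the sequence is basic or neutral, and the acetal, attached to an electron-poor alkene carbon, is slow to ionise during that wash.

Step 3
Reactants: 6 4-methylpent-3-enoic acid
Product: 7 ethyl 4-methylpent-3-enoate
Conditions: EtI, K2CO3, DMF, rt
Reagents that add atoms: iodoethane, CCI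
Why: SN2 O-alkylation of the carboxylate; avoiding acid prevents lactonisation of the β,γ-unsaturated acid onto its trisubstituted double bond, and the weak base does not move the double bond into conjugation.

Step 4
Reactants: 7 ethyl 4-methylpent-3-enoate
Product: 10 triisopropyl[(5-methylhex-4-en-1-yn-1-yl)oxy]silane, via dibromo enolate 8 (not isolated), via lithium ynolate 9 (not isolated)
Conditions: CH2Br2, lithium 2,2,6,6-tetramethylpiperidide, THF, −78 °C; LiN(SiMe3)2; n-BuLi, −78 °C to rt; then i-Pr3SiCl, −78 °C to rt
Reagents that add atoms: dibromomethane, BrCBr (supplies the new alkyne carbon); chlorotriisopropylsilane, CC(C)[Si](Cl)(C(C)C)C(C)C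
Why: Kowalski ester homologation stopped at the ynolate: LiCHBr2 adds to the ester, the dibromo ketone is enolised to 8, and bromine–lithium exchange followed by 1,2-shift of the alkyl group with loss of LiBr gives ynolate 9. The bulky silyl chloride silylates 9 on oxygen, and the triisopropylsilyl ynol ether is stable enough to be purified.

Step 5
Reactants: 5 (E)-1-diazo-5,5-dimethoxypent-3-en-2-one; 10 triisopropyl[(5-methylhex-4-en-1-yn-1-yl)oxy]silane
Product: 15 6-(dimethoxymethyl)-2-(3-methylbut-2-en-1-yl)-3-[(triisopropylsilyl)oxy]phenol, via vinylketene 11 (not isolated), via vinylcyclobutenone 12 (not isolated), via dienylketene 13 (not isolated), via cyclohexadienone 14 (not isolated)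
Conditions: hν (254 nm, quartz), ClCH2CH2Cl, rt; then 80 °C
Reagents that add atoms: none
Why: Irradiation expels nitrogen from 5 and the alkenyl group migrates to the former diazo carbon (photochemical Wolff rearrangement), giving vinylketene 11. The electrophilic ketene carbonyl carbon bonds to the prenyl-bearing carbon of 10, the nucleophilic terminus of the ynol ether, and the ketene α-carbon to the oxygen-bearing carbon, a regiospecific [2+2] cycloaddition that forms the C-2' to C-3' and C-4' to C-5' bonds in 12. Four-electron electrocyclic opening of 12, under the light or on warming, gives dienylketene 13; only the isomer with the ketene-bearing carbon and the vinyl group cis can react further, and because the opening is reversible the other isomer is returned to 12. Thermal six-electron disrotatory electrocyclisation of 13 forms the C-2' to C-1' bond and the only ring closed in this step, and 14 tautomerises to the phenol. The closest known reaction type is the second-generation Danheiser benzannulation of α-diazo enones with siloxyalkynes, which gives resorcinol monosilyl ethers. No stereocentre is formed that survives, since the sp3 carbons of 12 and 14 are transient. The step needs three selectivities: the regiochemistry of the [2+2] addition, secured by the polarisation of the siloxyalkyne, which puts the prenyl group at C-3' between the oxygens and the acetal carbon at C-1'; the differentiation of the oxygens, secured by construction because the ketene oxygen becomes the free 2'-hydroxyl and the alkyne oxygen keeps its silyl group; and reaction of the ketene with the alkyne in preference to the prenyl double bond, secured by the far higher nucleophilicity of the ynol ether. The acetal is inert to these neutral conditions.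

Step 6
Reactants: 15 6-(dimethoxymethyl)-2-(3-methylbut-2-en-1-yl)-3-[(triisopropylsilyl)oxy]phenol
Product: 17 8-(dimethoxymethyl)-2,2-dimethyl-5-[(triisopropylsilyl)oxy]-2H-chromene, via quinone methide 16 (not isolated)
Conditions: DDQ, benzene, 80 °C
Reagents that add atoms: none
Why: Oxidative cyclisation of an ortho-prenylphenol: DDQ removes hydride from the benzylic CH2, which is activated by the ortho hydroxyl and ortho silyloxy groups, and the hydroxyl proton is lost to give 16; oxa-6π electrocyclisation closes ring D. Only O-2' carries a proton, so the silylated O-4' cannot take part and the ring fusion is fixed.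

Step 7
Reactants: 17 8-(dimethoxymethyl)-2,2-dimethyl-5-[(triisopropylsilyl)oxy]-2H-chromene
Product: 19 5-hydroxy-2,2-dimethyl-2H-chromene-8-carbaldehyde, via desilylated acetal 18 (not isolated)
Conditions: Bu4NF, THF, 0 °C; then 1 M HCl, rt
Reagents that add atoms: water, O
Why: Fluoride cleaves the aryl silyl ether, and dilute acid then hydrolyses the dimethyl acetal, which the para oxygen makes very labile; the chromene tolerates brief contact with cold dilute acid. The silyl group is removed here because an aryl silyl ether para to a formyl or enone group would not survive hydroxide in step 11 or hydroperoxide in step 12.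

Step 8
Reactants: 19 5-hydroxy-2,2-dimethyl-2H-chromene-8-carbaldehyde
Product: 20 5-(methoxymethoxy)-2,2-dimethyl-2H-chromene-8-carbaldehyde
Conditions: MOMCl, K2CO3, acetone, rt
Reagents that add atoms: chloromethyl methyl ether, COCCl
Why: Williamson-type O-alkylation of an acidic para-formylphenol with a hard alkylating agent; the methoxymethyl ether is stable to the basic steps that follow and is removed together with those of ring A.

Step 9
Reactants: 21 1-(2,4,6-trihydroxyphenyl)ethanone; 22 1-bromo-3-methylbut-2-ene (first equivalent)
Product: 23 1-[2,4,6-trihydroxy-3,5-bis(3-methylbut-2-en-1-yl)phenyl]ethanone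
Conditions: 22 (2 equiv in all), aq. KOH, 0 °C to rt
Reagents that add atoms: 1-bromo-3-methylbut-2-ene, CC(C)=CCBr (the second equivalent of 22, which supplies the second prenyl group)
Why: Two successive C-alkylations of the phloroglucinol phenoxide by two equivalents of 22, favoured in water where the oxygens are solvated; the acetyl group leaves C-3 and C-5 as the only free ring positions, and each takes one prenyl group. Mono-, geminal di- and O-alkylated by-products are expected and are separated; the modest efficiency is accepted for a first step on inexpensive materials.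

Step 10
Reactants: 23 1-[2,4,6-trihydroxy-3,5-bis(3-methylbut-2-en-1-yl)phenyl]ethanone
Product: 24 1-[2,4,6-tris(methoxymethoxy)-3,5-bis(3-methylbut-2-en-1-yl)phenyl]ethanone
Conditions: NaH, MOMCl (excess), DMF, 0 °C to rt
Reagents that add atoms: chloromethyl methyl ether, COCCl (three equivalents, one for each hydroxyl)
Why: O-alkylation of the tris-phenoxide with a hard, oxocarbenium-like electrophile, which goes to oxygen even at the hindered, formerly chelated hydroxyls. All three must be masked: free phenoxides would deactivate the ketone in step 11, and a free ortho hydroxyl would divert step 12 into an Algar–Flynn–Oyamada cyclisation.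

Step 11
Reactants: 24 1-[2,4,6-tris(methoxymethoxy)-3,5-bis(3-methylbut-2-en-1-yl)phenyl]ethanone; 20 5-(methoxymethoxy)-2,2-dimethyl-2H-chromene-8-carbaldehyde
Product: 25 (2E)-3-[5-(methoxymethoxy)-2,2-dimethyl-2H-chromen-8-yl]-1-[2,4,6-tris(methoxymethoxy)-3,5-bis(3-methylbut-2-en-1-yl)phenyl]prop-2-en-1-one
Conditions: KOH, EtOH/THF/H2O, rt
Reagents that add atoms: none
Why: Claisen–Schmidt condensation of the methyl ketone enolate with the non-enolisable aldehyde; E1cB loss of water gives the E-enone. All protecting groups are acetals and are inert to hydroxide.

Step 12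
Reactants: 25 (2E)-3-[5-(methoxymethoxy)-2,2-dimethyl-2H-chromen-8-yl]-1-[2,4,6-tris(methoxymethoxy)-3,5-bis(3-methylbut-2-en-1-yl)phenyl]prop-2-en-1-one
Product: 26 rac-[(2R,3S)-3-[5-(methoxymethoxy)-2,2-dimethyl-2H-chromen-8-yl]oxiran-2-yl][2,4,6-tris(methoxymethoxy)-3,5-bis(3-methylbut-2-en-1-yl)phenyl]methanone
Conditions: 30% H2O2, NaOH, MeOH/THF, 0 °C to rt
Reagents that add atoms: hydrogen peroxide, OO
Why: Weitz–Scheffer epoxidation: hydroperoxide adds conjugately to the enone and the enolate closes onto oxygen, so the electron-rich prenyl and chromene double bonds are untouched. Closure from the more stable enolate rotamer gives the trans (2R*,3S*) epoxide as a racemate; both stereocentres disappear in steps 13 and 14.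

Step 13
Reactants: 26 rac-[(2R,3S)-3-[5-(methoxymethoxy)-2,2-dimethyl-2H-chromen-8-yl]oxiran-2-yl][2,4,6-tris(methoxymethoxy)-3,5-bis(3-methylbut-2-en-1-yl)phenyl]methanone
Product: 27 2-[5-(methoxymethoxy)-2,2-dimethyl-2H-chromen-8-yl]-3-oxo-3-[2,4,6-tris(methoxymethoxy)-3,5-bis(3-methylbut-2-en-1-yl)phenyl]propanal
Conditions: BF3·OEt2, CH2Cl2, −78 to −20 °C
Reagents that add atoms: none
Why: Lewis acid-promoted rearrangement of an α,β-epoxy ketone (Meinwald-type semipinacol shift): the epoxide opens at the benzylic carbon, whose cation is stabilised by the ortho and para oxygens of ring B, and the aroyl group shifts from the α to the β carbon, leaving the aldehyde. This makes the C-3 to C-4 bond of the isoflavone; the new stereocentre is racemic, enolisable and lost in step 14.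

Step 14
Reactants: 27 2-[5-(methoxymethoxy)-2,2-dimethyl-2H-chromen-8-yl]-3-oxo-3-[2,4,6-tris(methoxymethoxy)-3,5-bis(3-methylbut-2-en-1-yl)phenyl]propanal
Product: 30 Kanzonol L (5,7-dihydroxy-3-(5-hydroxy-2,2-dimethyl-2H-chromen-8-yl)-6,8-bis(3-methylbut-2-en-1-yl)-4H-chromen-4-one), via tetraphenol formyl ketone 28 (not isolated), via hydroxyisoflavanone 29 (not isolated)
Conditions: 3 M HCl, MeOH/THF, 50 °C
Reagents that add atoms: none
Why: Acid-catalysed methanolysis of the four methoxymethyl acetals frees the phenols of 28; the hydroxyl ortho to the ketone adds to the aldehyde (6-exo-trig, giving 29) and loss of water aromatises ring C. Dilute acid and short heating are chosen to limit addition of the phenols to the prenyl double bonds; any material that already lost its ortho protecting group and cyclised in step 13 converges here.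

## Compound list

1 | 2,2-dimethoxyacetaldehyde | COC(OC)C=O | starting material
2 | 1-(triphenyl-λ5-phosphanylidene)propan-2-one | CC(=O)C=P(c1ccccc1)(c1ccccc1)c1ccccc1 | starting material
3 | (E)-5,5-dimethoxypent-3-en-2-one | CC(=O)/C=C/C(OC)OC | intermediate
4 | (E)-1,1,1-trifluoro-7,7-dimethoxyhept-5-ene-2,4-dione | COC(OC)/C=C/C(=O)CC(=O)C(F)(F)F | intermediate
5 | (E)-1-diazo-5,5-dimethoxypent-3-en-2-one | COC(OC)/C=C/C(=O)C=[N+]=[N-] | intermediate
6 | 4-methylpent-3-enoic acid | CC(C)=CCC(=O)O | starting material
7 | ethyl 4-methylpent-3-enoate | CCOC(=O)CC=C(C)C | intermediate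
8 | lithium 1,1-dibromo-5-methylhexa-1,4-dien-2-olate | [Li+].[O-]C(CC=C(C)C)=C(Br)Br | intermediate
9 | lithium 5-methylhex-4-en-1-yn-1-olate | [Li+].[O-]C#CCC=C(C)C | intermediate
10 | triisopropyl[(5-methylhex-4-en-1-yn-1-yl)oxy]silane | CC(C)=CCC#CO[Si](C(C)C)(C(C)C)C(C)C | intermediate
11 | (3E)-5,5-dimethoxypenta-1,3-dien-1-one | O=C=C/C=C/C(OC)OC | intermediate
12 | 4-[(1E)-3,3-dimethoxyprop-1-en-1-yl]-2-(3-methylbut-2-en-1-yl)-3-[(triisopropylsilyl)oxy]cyclobut-2-en-1-one (racemic) | COC(OC)/C=C/C1C(=O)C(CC=C(C)C)=C1O[Si](C(C)C)(C(C)C)C(C)C | intermediate
13 | (3E,5E)-7,7-dimethoxy-2-(3-methylbut-2-en-1-yl)-3-[(triisopropylsilyl)oxy]hepta-1,3,5-trien-1-one | O=C=C(CC=C(C)C)/C(O[Si](C(C)C)(C(C)C)C(C)C)=C\C=C\C(OC)OC | intermediate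
14 | 6-(dimethoxymethyl)-2-(3-methylbut-2-en-1-yl)-3-[(triisopropylsilyl)oxy]cyclohexa-2,4-dien-1-one (racemic) | COC(OC)C1C=CC(O[Si](C(C)C)(C(C)C)C(C)C)=C(CC=C(C)C)C1=O | intermediate
15 | 6-(dimethoxymethyl)-2-(3-methylbut-2-en-1-yl)-3-[(triisopropylsilyl)oxy]phenol | COC(OC)c1ccc(O[Si](C(C)C)(C(C)C)C(C)C)c(CC=C(C)C)c1O | intermediate
16 | (6Z)-2-(dimethoxymethyl)-6-(3-methylbut-2-en-1-ylidene)-5-[(triisopropylsilyl)oxy]cyclohexa-2,4-dien-1-one | O=C1/C(=C\C=C(C)C)C(O[Si](C(C)C)(C(C)C)C(C)C)=CC=C1C(OC)OC | intermediate
17 | 8-(dimethoxymethyl)-2,2-dimethyl-5-[(triisopropylsilyl)oxy]-2H-chromene | COC(OC)c1ccc(O[Si](C(C)C)(C(C)C)C(C)C)c2C=CC(C)(C)Oc12 | intermediate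
18 | 8-(dimethoxymethyl)-2,2-dimethyl-2H-chromen-5-ol (present as its tetrabutylammonium phenoxide) | COC(OC)c1ccc(O)c2C=CC(C)(C)Oc12 | intermediate
19 | 5-hydroxy-2,2-dimethyl-2H-chromene-8-carbaldehyde | O=Cc1ccc(O)c2C=CC(C)(C)Oc12 | intermediate
20 | 5-(methoxymethoxy)-2,2-dimethyl-2H-chromene-8-carbaldehyde | COCOc1ccc(C=O)c2OC(C)(C)C=Cc12 | intermediate
21 | 1-(2,4,6-trihydroxyphenyl)ethanone | CC(=O)c1c(O)cc(O)cc1O | starting material
22 | 1-bromo-3-methylbut-2-ene | CC(C)=CCBr | starting material
23 | 1-[2,4,6-trihydroxy-3,5-bis(3-methylbut-2-en-1-yl)phenyl]ethanone | CC(=O)c1c(O)c(CC=C(C)C)c(O)c(CC=C(C)C)c1O | intermediate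
24 | 1-[2,4,6-tris(methoxymethoxy)-3,5-bis(3-methylbut-2-en-1-yl)phenyl]ethanone | COCOc1c(CC=C(C)C)c(OCOC)c(CC=C(C)C)c(OCOC)c1C(C)=O | intermediate
25 | (2E)-3-[5-(methoxymethoxy)-2,2-dimethyl-2H-chromen-8-yl]-1-[2,4,6-tris(methoxymethoxy)-3,5-bis(3-methylbut-2-en-1-yl)phenyl]prop-2-en-1-one | COCOc1c(CC=C(C)C)c(OCOC)c(CC=C(C)C)c(OCOC)c1C(=O)/C=C/c1ccc(OCOC)c2C=CC(C)(C)Oc12 | intermediate
26 | rac-[(2R,3S)-3-[5-(methoxymethoxy)-2,2-dimethyl-2H-chromen-8-yl]oxiran-2-yl][2,4,6-tris(methoxymethoxy)-3,5-bis(3-methylbut-2-en-1-yl)phenyl]methanone (trans, one enantiomer drawn) | COCOc1c(CC=C(C)C)c(OCOC)c(CC=C(C)C)c(OCOC)c1C(=O)[C@@H]1O[C@H]1c1ccc(OCOC)c2C=CC(C)(C)Oc12 | intermediate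
27 | 2-[5-(methoxymethoxy)-2,2-dimethyl-2H-chromen-8-yl]-3-oxo-3-[2,4,6-tris(methoxymethoxy)-3,5-bis(3-methylbut-2-en-1-yl)phenyl]propanal (racemic, enolisable) | COCOc1c(CC=C(C)C)c(OCOC)c(CC=C(C)C)c(OCOC)c1C(=O)C(C=O)c1ccc(OCOC)c2C=CC(C)(C)Oc12 | intermediate
28 | 2-(5-hydroxy-2,2-dimethyl-2H-chromen-8-yl)-3-oxo-3-[2,4,6-trihydroxy-3,5-bis(3-methylbut-2-en-1-yl)phenyl]propanal (racemic, enolisable) | CC(C)=CCc1c(O)c(CC=C(C)C)c(O)c(C(=O)C(C=O)c2ccc(O)c3C=CC(C)(C)Oc23)c1O | intermediate
29 | 2,5,7-trihydroxy-3-(5-hydroxy-2,2-dimethyl-2H-chromen-8-yl)-6,8-bis(3-methylbut-2-en-1-yl)-2,3-dihydro-4H-chromen-4-one (mixture of diastereomers) | CC(C)=CCc1c(O)c(CC=C(C)C)c2OC(O)C(c3ccc(O)c4C=CC(C)(C)Oc34)C(=O)c2c1O | intermediate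
30 | Kanzonol L (5,7-dihydroxy-3-(5-hydroxy-2,2-dimethyl-2H-chromen-8-yl)-6,8-bis(3-methylbut-2-en-1-yl)-4H-chromen-4-one) | CC(C)=CCc1c(O)c(CC=C(C)C)c2occ(-c3ccc(O)c4c3OC(C)(C)C=C4)c(=O)c2c1O | target

## Step count and least certain steps

Total step count: 14. Longest linear sequence: 10 steps (1, 2, 5, 6, 7, 8, 11, 12, 13, 14; the branch through steps 3 and 4 is equally long). The ring A branch (steps 9 and 10) joins at step 11.

Step 5 (key step).
- What may go wrong: inefficient capture of the vinylketene, through ketene dimerisation, photodecomposition of the siloxyalkyne, or carbene-type side reactions such as cyclopropanation of the prenyl double bond if nitrogen loss and migration are not concerted.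
- What may go wrong: acylation of the product phenol by a second ketene.
- What may go wrong: loss of methanol from the salicyl acetal during the heating phase.
- Fallback: ring B would be taken from an aromatic precursor, trading the built-in differentiation of the oxygens for one based on hydrogen bonding. It sets out from prenyl bromide 22. C-alkylation of 2,4-dihydroxybenzaldehyde F1 with 22 in aqueous KOH should give, after separation from the 5-prenyl and O-prenyl isomers, 2,4-dihydroxy-3-(3-methylbut-2-en-1-yl)benzaldehyde F2. MOMCl and K2CO3 in acetone should etherify only the non-chelated 4-hydroxyl to give 2-hydroxy-4-(methoxymethoxy)-3-(3-methylbut-2-en-1-yl)benzaldehyde F3. DDQ in hot benzene then closes the pyran on the one remaining hydroxyl, and the route is rejoined at aldehyde 20.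

Step 4.
- What may go wrong: deprotonation of the β,γ-unsaturated ester at its doubly activated CH2 in place of addition of LiCHBr2.
- What may go wrong: enolisation of the dibromo ketone toward the allylic side.
- What may go wrong: base-induced migration of the skipped enyne into an allene or a conjugated enyne under the excess of strong base.
- Fallback: the ynolate is made by oxidation of an acetylide in place of ester homologation. It sets out from 22. Coupling with ethynylmagnesium bromide and catalytic CuCl in THF should give 5-methylhex-4-en-1-yne F4. n-BuLi converts it into lithium 5-methylhex-4-en-1-yn-1-ide F5, which attacks the electrophilic oxygen of lithium tert-butyl peroxide (from tert-butyl hydroperoxide and LiN(SiMe3)2) to give the same ynolate 9. Silylation with i-Pr3SiCl rejoins the route at 10.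

Step 6.
- What may go wrong: hydride abstraction from the acetal carbon, which is also benzylic and stabilised by two oxygens, in competition with abstraction from the prenyl CH2.
- What may go wrong: acetal cleavage by the acidic hydroquinone formed, which leaves a chelated and less reactive phenol.
- Fallback: a non-oxidative closure followed by elimination, setting out from 15. PhSeCl with K2CO3 in CH2Cl2 at −78 °C should form a seleniranium ion on the prenyl double bond, which the free hydroxyl opens at the tertiary carbon to give 8-(dimethoxymethyl)-2,2-dimethyl-3-(phenylselanyl)-5-[(triisopropylsilyl)oxy]chromane F6. H2O2 in THF oxidises it to the corresponding selenoxide F7. Its syn elimination can only take a benzylic hydrogen, because the other neighbouring carbon is quaternary, and it delivers chromene 17.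

Step 13.
- What may go wrong: Lewis acid-assisted loss of methoxymethyl groups, above all the two that can chelate boron beside the ketone, followed by acid-triggered addition of the freed phenols to the neighbouring prenyl double bonds.
- What may go wrong: capture of the benzylic cation by fluoride, or a hydride shift in place of the aroyl shift.
- Fallback: the protecting group is changed to one that neither chelates nor ionises and that is removed without acid. It sets out from 19 and 23. Allyl bromide and K2CO3 in DMF should give 2,2-dimethyl-5-(prop-2-en-1-yloxy)-2H-chromene-8-carbaldehyde F8 and 1-[3,5-bis(3-methylbut-2-en-1-yl)-2,4,6-tris(prop-2-en-1-yloxy)phenyl]ethanone F9. Condensation, epoxidation and aroyl shift under the conditions of steps 11 to 13 lead through the tetraallyl chalcone F10 and the tetraallyl epoxide F11 to the tetraallyl formyl ketone F12. Pd(PPh3)4 (zerovalent palladium) with sodium p-toluenesulfinate in THF/MeOH then removes the four allyl groups under neutral conditions to give 28, which closes through 29 to the target 30 on addition of acetic acid. This line also takes the mineral acid out of step 14, where prolonged exposure would threaten the prenylated phenols in the same way.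

## Further compounds

F1 | step 5 | 2,4-dihydroxybenzaldehyde | O=Cc1ccc(O)cc1O
F2 | step 5 | 2,4-dihydroxy-3-(3-methylbut-2-en-1-yl)benzaldehyde | O=Cc1ccc(O)c(CC=C(C)C)c1O
F3 | step 5 | 2-hydroxy-4-(methoxymethoxy)-3-(3-methylbut-2-en-1-yl)benzaldehyde | COCOc1ccc(C=O)c(O)c1CC=C(C)C
F4 | step 4 | 5-methylhex-4-en-1-yne | C#CCC=C(C)C
F5 | step 4 | lithium 5-methylhex-4-en-1-yn-1-ide | [Li+].[C-]#CCC=C(C)C
F6 | step 6 | 8-(dimethoxymethyl)-2,2-dimethyl-3-(phenylselanyl)-5-[(triisopropylsilyl)oxy]chromane (racemic) | COC(OC)c1ccc(O[Si](C(C)C)(C(C)C)C(C)C)c2CC([Se]c3ccccc3)C(C)(C)Oc12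
F7 | step 6 | 8-(dimethoxymethyl)-2,2-dimethyl-3-(phenylseleninyl)-5-[(triisopropylsilyl)oxy]chromane (mixture of diastereomers) | COC(OC)c1ccc(O[Si](C(C)C)(C(C)C)C(C)C)c2CC([Se](=O)c3ccccc3)C(C)(C)Oc12
F8 | step 13 | 2,2-dimethyl-5-(prop-2-en-1-yloxy)-2H-chromene-8-carbaldehyde | C=CCOc1ccc(C=O)c2OC(C)(C)C=Cc12
F9 | step 13 | 1-[3,5-bis(3-methylbut-2-en-1-yl)-2,4,6-tris(prop-2-en-1-yloxy)phenyl]ethanone | C=CCOc1c(CC=C(C)C)c(OCC=C)c(CC=C(C)C)c(OCC=C)c1C(C)=O
F10 | step 13 | (2E)-3-[2,2-dimethyl-5-(prop-2-en-1-yloxy)-2H-chromen-8-yl]-1-[3,5-bis(3-methylbut-2-en-1-yl)-2,4,6-tris(prop-2-en-1-yloxy)phenyl]prop-2-en-1-one | C=CCOc1c(CC=C(C)C)c(OCC=C)c(CC=C(C)C)c(OCC=C)c1C(=O)/C=C/c1ccc(OCC=C)c2C=CC(C)(C)Oc12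
F11 | step 13 | rac-[(2R,3S)-3-[2,2-dimethyl-5-(prop-2-en-1-yloxy)-2H-chromen-8-yl]oxiran-2-yl][3,5-bis(3-methylbut-2-en-1-yl)-2,4,6-tris(prop-2-en-1-yloxy)phenyl]methanone | C=CCOc1c(CC=C(C)C)c(OCC=C)c(CC=C(C)C)c(OCC=C)c1C(=O)[C@@H]1O[C@H]1c1ccc(OCC=C)c2C=CC(C)(C)Oc12
F12 | step 13 | 2-[2,2-dimethyl-5-(prop-2-en-1-yloxy)-2H-chromen-8-yl]-3-oxo-3-[3,5-bis(3-methylbut-2-en-1-yl)-2,4,6-tris(prop-2-en-1-yloxy)phenyl]propanal (racemic, enolisable) | C=CCOc1c(CC=C(C)C)c(OCC=C)c(CC=C(C)C)c(OCC=C)c1C(=O)C(C=O)c1ccc(OCC=C)c2C=CC(C)(C)Oc12
A1 | alternative 1 | 3-[5-{[tert-butyl(dimethyl)silyl]oxy}-2,2-dimethyl-2H-chromen-8-yl]-5,7-dihydroxy-6,8-bis(3-methylbut-2-en-1-yl)-4H-chromen-4-one | CC(C)=CCc1c(O)c(CC=C(C)C)c2occ(-c3ccc(O[Si](C)(C)C(C)(C)C)c4c3OC(C)(C)C=C4)c(=O)c2c1O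
A2 | alternative 1 | 3-[5-{[tert-butyl(dimethyl)silyl]oxy}-2,2-dimethyl-2H-chromen-8-yl]-5,7-bis[(2-methylbut-3-en-2-yl)oxy]-4H-chromen-4-one | C=CC(C)(C)Oc1cc(OC(C)(C)C=C)c2c(=O)c(-c3ccc(O[Si](C)(C)C(C)(C)C)c4C=CC(C)(C)Oc34)coc2c1
A3 | alternative 2 | 5,7-bis(methoxymethoxy)-3-[5-(methoxymethoxy)-2,2-dimethyl-2H-chromen-8-yl]-6,8-bis(3-methylbut-2-en-1-yl)-4H-chromen-4-one | CC(C)=CCc1c(OCOC)c(CC=C(C)C)c2occ(-c3ccc(OCOC)c4c3OC(C)(C)C=C4)c(=O)c2c1OCOC
A4 | alternative 2 | 3,5-bis(methoxymethoxy)-2,4-bis(3-methylbut-2-en-1-yl)-6-(trimethylsilyl)phenyl trifluoromethanesulfonate | COCOc1c(CC=C(C)C)c(OCOC)c(CC=C(C)C)c(OS(=O)(=O)C(F)(F)F)c1[Si](C)(C)C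
A5 | alternative 2 | (2E)-3-methoxy-2-[5-(methoxymethoxy)-2,2-dimethyl-2H-chromen-8-yl]prop-2-enoic acid | CO/C=C(/C(=O)O)c1ccc(OCOC)c2C=CC(C)(C)Oc12
A6 | alternative 3 | methyl 2,4-dihydroxy-3-(3-methylbut-2-en-1-yl)benzoate | COC(=O)c1ccc(O)c(CC=C(C)C)c1O
A7 | alternative 3 | methyl 7,7-dimethoxy-4-(3-methylbut-2-en-1-yl)-3,5-dioxoheptanoate (racemic, enolisable) | COC(=O)CC(=O)C(CC=C(C)C)C(=O)CC(OC)OC
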